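The imidazole is read as a disguised tyrosine: N3, ring carbon C4 and its 4-oxybenzyl arm are the amino nitrogen, Cα and side chain of tyrosine, and ring carbon C5 is the carboxyl carbon. Everything rests on the bond between C5 and the CH2 of the 4-methoxybenzyl group. The key step makes it by adding 4-methoxybenzylmagnesium chloride to the Weinreb amide of Boc-Tyr(tBu)-OH; one operation unites both aryl arms and fixes C5 at the acyl oxidation level in an α-amino ketone that holds every skeletal atom but C2 and N1. Formamidine then supplies C2 and N1 to close the imidazole ring, and phenol O-sulfation ends the route.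

Key step: step 2

Remark on the chemistry: the target has no stereocentre, so no enantiomer has to be controlled; the (S)-centre of the tyrosine building block is sacrificial and becomes the sp2 ring carbon C4 in step 3.

Step 1
Reactants: 1 Boc-Tyr(tBu)-OH, (2S)-2-[(tert-butoxycarbonyl)amino]-3-(4-tert-butoxyphenyl)propanoic acid
Product: 2 tert-butyl N-[(2S)-3-(4-tert-butoxyphenyl)-1-[methoxy(methyl)amino]-1-oxopropan-2-yl]carbamate
Conditions: MeNHOMe·HCl (1.2 equiv), EDC·HCl, HOBt (cat.), N-methylmorpholine, CH2Cl2, 0 °C → rt
Reagents that add atoms: N,O-dimethylhydroxylamine hydrochloride (CNOC.Cl)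
Why: Carbodiimide/HOBt amide coupling of a urethane-protected amino acid with N,O-dimethylhydroxylamine is the standard preparation of a Weinreb amide and leaves the Boc group and the aryl tert-butyl ether untouched.

Step 2
Reactants: 2 tert-butyl N-[(2S)-3-(4-tert-butoxyphenyl)-1-[methoxy(methyl)amino]-1-oxopropan-2-yl]carbamate, 3 4-methoxybenzylmagnesium chloride
Product: 5 tert-butyl N-[(2S)-1-(4-tert-butoxyphenyl)-4-(4-methoxyphenyl)-3-oxobutan-2-yl]carbamate, via magnesium hemiaminal chelate 4 (not isolated)
Conditions: 3 (2.5 equiv, 0.25 M in THF), THF, −20 → 0 °C; then 1 M aq. HCl, 0 °C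
Reagents that add atoms: none
Why: Weinreb–Nahm ketone synthesis: the first equivalent of 3 deprotonates the carbamate N–H, the second adds to the amide carbonyl to give the five-membered O–Mg–OMe chelate 4, which cannot collapse before the acid quench, so a second addition to the ketone is excluded. The closest known reaction type is the addition of benzylic Grignard reagents to Weinreb amides of N-Boc amino acids. No ring is closed and no stereocentre of the target is set; the hemiaminal carbon of 4 is transient and the Cα centre of 2 later becomes the sp2 ring carbon C4, so its configurational integrity is irrelevant. The step needs mono-addition at the amide carbonyl (not at the Boc carbonyl, and without proton abstraction at Cα) and attack through the benzylic carbon of 3 rather than through its ortho position; the N-methoxy chelate, the anionic carbamate and the low temperature should secure the former, and the hindered, moderately reactive amide electrophile should favour normal benzylic addition.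

Step 3
Reactants: 5 tert-butyl N-[(2S)-1-(4-tert-butoxyphenyl)-4-(4-methoxyphenyl)-3-oxobutan-2-yl]carbamate
Product: 7 4-{[5-(4-methoxybenzyl)-1H-imidazol-4-yl]methyl}phenol, via amino ketone trifluoroacetate 6 (not isolated)
Conditions: TFA/CH2Cl2/H2O (10:10:1), rt; concentrate; then formamidine acetate (6 equiv), liq. NH3, sealed vessel, rt
Reagents that add atoms: formamidine acetate (N=CN.CC(=O)O)
Why: Acidolysis removes the Boc group and the aryl tert-butyl ether by loss of tert-butyl cations, and the α-amino ketone then undergoes an amidine-type imidazole annulation with formamidine (transamidination at the amine, cyclodehydration onto the ketone, aromatisation), which turns the sacrificial stereocentre into sp2 C4 and leads to the same N–H-tautomeric imidazole whichever nitrogen ends up next to which carbon.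

Step 4
Reactants: 7 4-{[5-(4-methoxybenzyl)-1H-imidazol-4-yl]methyl}phenol
Product: 8 melanocin F, 4-{[5-(4-methoxybenzyl)-1H-imidazol-4-yl]methyl}phenyl hydrogen sulfate
Conditions: SO3·pyridine (3 equiv), pyridine, rt; then H2O/MeOH; RP-18 chromatography (zwitterion)
Reagents that add atoms: sulfur trioxide–pyridine complex (O=S(=O)=O.c1ccncc1)
Why: Phenol O-sulfation with the SO3·pyridine complex is the standard route to aryl hydrogen sulfates; the basic imidazole should take up the proton to give the inner salt, and transient N-sulfonation of the imidazole is reversed by the aqueous methanol work-up.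

Compound list
1 | Boc-Tyr(tBu)-OH, (2S)-2-[(tert-butoxycarbonyl)amino]-3-(4-tert-butoxyphenyl)propanoic acid | CC(C)(C)OC(=O)N[C@@H](Cc1ccc(OC(C)(C)C)cc1)C(=O)O | starting material
2 | tert-butyl N-[(2S)-3-(4-tert-butoxyphenyl)-1-[methoxy(methyl)amino]-1-oxopropan-2-yl]carbamate (Weinreb amide) | CC(C)(C)OC(=O)N[C@@H](Cc1ccc(OC(C)(C)C)cc1)C(=O)N(C)OC | intermediate
3 | 4-methoxybenzylmagnesium chloride | COc1ccc(C[Mg]Cl)cc1 | starting material
4 | N,O-bis(chloromagnesio) tetrahedral adduct of 2 and 3 (magnesium hemiaminal chelate; hemiaminal carbon unassigned and transient) | CC(C)(C)OC(=O)N([Mg]Cl)[C@@H](Cc1ccc(OC(C)(C)C)cc1)C(O[Mg]Cl)(Cc1ccc(OC)cc1)N(C)OC | intermediate (not isolated)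
5 | tert-butyl N-[(2S)-1-(4-tert-butoxyphenyl)-4-(4-methoxyphenyl)-3-oxobutan-2-yl]carbamate | CC(C)(C)OC(=O)N[C@@H](Cc1ccc(OC(C)(C)C)cc1)C(=O)Cc1ccc(OC)cc1 | intermediate
6 | (3S)-3-amino-4-(4-hydroxyphenyl)-1-(4-methoxyphenyl)butan-2-one trifluoroacetate | N[C@@H](Cc1ccc(O)cc1)C(=O)Cc1ccc(OC)cc1.OC(=O)C(F)(F)F | intermediate (not isolated)
7 | 4-{[5-(4-methoxybenzyl)-1H-imidazol-4-yl]methyl}phenol | COc1ccc(Cc2[nH]cnc2Cc2ccc(O)cc2)cc1 | intermediate
8 | melanocin F, 4-{[5-(4-methoxybenzyl)-1H-imidazol-4-yl]methyl}phenyl hydrogen sulfate | COc1ccc(Cc2[nH]cnc2Cc2ccc(OS(=O)(=O)O)cc2)cc1 | target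

Total step count: 4. Longest linear sequence: 4 steps (1 → 2 → 5 → 7 → 8); 3 is a commercial reagent solution.

Steps most likely to fail

Step 3. The liberated α-amino ketone may condense with itself (dihydropyrazine formation) faster than it is captured by formamidine, and the tert-butyl cations released in the acidolysis may alkylate the two electron-rich rings. The fallback sets out from 5 and comes back at 7. The acidolysis is run as before, but the salt 6 is isolated and the amine is formylated as it is set free (HCO2H, EDC·HCl, N-methylmorpholine, CH2Cl2, 0 °C). This should give N-[(2S)-1-(4-hydroxyphenyl)-4-(4-methoxyphenyl)-3-oxobutan-2-yl]formamide F1, which can no longer dimerise. Heating it with excess NH4OAc in AcOH (Davidson-type cyclisation of an α-acylamino ketone) should then close the imidazole and give 7.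

Step 4. Sulfonation at the imidazole nitrogen may compete with O-sulfation, and the aryl sulfate may be hydrolysed by acid during isolation of the zwitterion. The fallback sets out from 7 and comes back at 8. The phenol is converted with SO2F2 and Et3N in CH2Cl2 (SuFEx) into the robust, chromatographable aryl fluorosulfate 4-{[5-(4-methoxybenzyl)-1H-imidazol-4-yl]methyl}phenyl sulfurofluoridate F2. The sulfate is then unmasked under basic, non-hydrolytic conditions (Cs2CO3, ethylene glycol, rt) and neutralised to 8.

Step 2. The titre of the benzylic Grignard reagent may be lost to Wurtz-type homocoupling, proton abstraction at Cα may compete with addition, and the benzyl nucleophile may attack through its ortho position. The fallback sets out from 1 and comes back at 5, and forms the same carbon–carbon bond by a palladium-catalysed acyl cross-coupling of a non-basic organozinc. Acid 1 is converted (EtSH, EDC·HCl, DMAP cat., CH2Cl2) into the thioester S-ethyl (2S)-2-[(tert-butoxycarbonyl)amino]-3-(4-tert-butoxyphenyl)propanethioate F3. Fukuyama coupling of F3 with commercial 4-methoxybenzylzinc chloride (PdCl2(PPh3)2 cat., THF/toluene, rt) should give ketone 5 without over-addition.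

Further compounds
F1 | step 3 | N-[(2S)-1-(4-hydroxyphenyl)-4-(4-methoxyphenyl)-3-oxobutan-2-yl]formamide | O=CN[C@@H](Cc1ccc(O)cc1)C(=O)Cc1ccc(OC)cc1
F2 | step 4 | 4-{[5-(4-methoxybenzyl)-1H-imidazol-4-yl]methyl}phenyl sulfurofluoridate | COc1ccc(Cc2[nH]cnc2Cc2ccc(OS(=O)(=O)F)cc2)cc1
F3 | step 2 | S-ethyl (2S)-2-[(tert-butoxycarbonyl)amino]-3-(4-tert-butoxyphenyl)propanethioate | CC(C)(C)OC(=O)N[C@@H](Cc1ccc(OC(C)(C)C)cc1)C(=O)SCC
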